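**Retrosynthetic overview**

- The target is (2S)-5,4'-dihydroxy-6,7-dimethoxy-8-prenylflavanone. The plan rests on the guaiacol unit of ring A (C5–OH next to C6–OMe): its two-electron oxidation gives a C6 dimethyl ketal dienone in which C8a, the carbon that must carry O1, is β to both the C5 carbonyl and the C4 ketone.
- Key disconnection C8a–O1: ring C is closed last, on a ring A that still has H at C8a, from an open-chain (S)-β-hydroxy ketone. The C2–O bond is never broken.
- C2–C3 disconnection: a catalytic asymmetric Mukaiyama aldol between the bis-silylated 2'-hydroxy-3',4'-dimethoxy-5'-prenylacetophenone and 4-(tert-butyldimethylsilyloxy)benzaldehyde sets C2.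
- The C8 prenyl group (C5' of the acetophenone) comes from O-prenylation and a para-Claisen–Cope shift; both ortho positions are blocked.
- Ring order: rings A and B are bought, ring C is the only ring formed (step 5), and desilylation ends the route.

Key step: step 5

Remark: the ring B phenol is carried as a tert-butyldimethylsilyl ether, because the aldehyde is commercial and the final unmasking then uses buffered fluoride instead of protic acid on the prenyl group and the benzylic C2–O1 ether.

Assumption: the (S,S)-enantiomer of the bisphosphoramide catalyst (two (S)-N,N'-dimethyl-1,1'-binaphthyl-2,2'-diamine phosphoramide units joined by an N,N'-dimethylpentane-1,5-diamine tether) is taken as the one that directs Si-face addition to aromatic aldehydes. If the first run shows the opposite sense, the (R,R)-enantiomer is used with no other change.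

**Step 1**
Reactants: 1 2'-hydroxy-3',4'-dimethoxyacetophenone; 2 prenyl bromide
Product: 3 1-[3,4-dimethoxy-2-(3-methylbut-2-enyloxy)phenyl]ethanone
Conditions: K2CO3, DMF, 60 °C
Reagents that add atoms: none
Why: Williamson O-alkylation of the chelated phenol by a reactive allylic bromide under carbonate base, which leaves the methyl ketone untouched.

**Step 2**
Reactants: 3 1-[3,4-dimethoxy-2-(3-methylbut-2-enyloxy)phenyl]ethanone
Product: 6 1-[2-hydroxy-3,4-dimethoxy-5-(3-methylbut-2-enyl)phenyl]ethanone, via ortho-dienone 4 (not isolated), via para-dienone 5 (not isolated)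
Conditions: N,N-diethylaniline, 190 °C, argon, sealed tube
Reagents that add atoms: none
Why: para-Claisen rearrangement: both ortho carbons of the aryl prenyl ether are substituted, so the first [3,3] shift gives a blocked ortho-dienone that can only pass the allyl unit on by a Cope [3,3] shift to C5', where tautomerisation should restore the phenol with the prenyl group in its normal form.

**Step 3**
Reactants: 6 1-[2-hydroxy-3,4-dimethoxy-5-(3-methylbut-2-enyl)phenyl]ethanone
Product: 7 trimethyl{1-[3,4-dimethoxy-5-(3-methylbut-2-enyl)-2-(trimethylsilyloxy)phenyl]ethenyloxy}silane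
Conditions: TMSOTf (2.4 equiv), Et3N (3.5 equiv), CH2Cl2, 0 °C to rt; pentane trituration, used crude
Reagents that add atoms: trimethylsilyl trifluoromethanesulfonate (TMSOTf), C[Si](C)(C)OS(=O)(=O)C(F)(F)F
Why: soft enolisation and silylation turn the methyl ketone into its trimethylsilyl enol ether and cap the phenol as a labile trimethylsilyl ether, so that no acidic proton meets the Lewis acid of step 4.

**Step 4**
Reactants: 7 trimethyl{1-[3,4-dimethoxy-5-(3-methylbut-2-enyl)-2-(trimethylsilyloxy)phenyl]ethenyloxy}silane; 8 4-(tert-butyldimethylsilyloxy)benzaldehyde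
Product: 10 (S)-3-[4-(tert-butyldimethylsilyloxy)phenyl]-3-hydroxy-1-[2-hydroxy-3,4-dimethoxy-5-(3-methylbut-2-enyl)phenyl]propan-1-one, via trichlorosilyl aldolate 9 (not isolated)
Conditions: SiCl4 (1.5 equiv), (S,S)-bisphosphoramide (5 mol %), iPr2NEt (10 mol %), CH2Cl2, −78 °C; then cold sat. aq. NaHCO3
Reagents that add atoms: none
Why: catalytic enantioselective Mukaiyama aldol addition under Lewis-base activation of SiCl4, in which the phosphoramide-bound trichlorosilyl cation binds aldehyde 8 and the enol silane adds to its Si face, so the (S)-carbinol is set by the catalyst, while the bicarbonate work-up hydrolyses the O–SiCl3 and ArO–SiMe3 bonds and should leave the aryl tert-butyldimethylsilyl ether in place.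

**Step 5**
Reactants: 10 (S)-3-[4-(tert-butyldimethylsilyloxy)phenyl]-3-hydroxy-1-[2-hydroxy-3,4-dimethoxy-5-(3-methylbut-2-enyl)phenyl]propan-1-one
Product: 13 (2S)-2-[4-(tert-butyldimethylsilyloxy)phenyl]-5-hydroxy-6,7-dimethoxy-8-(3-methylbut-2-enyl)chroman-4-one, via ketal dienone 11 (not isolated), via oxa-Michael adduct 12 (not isolated)
Conditions: PhI(OAc)2 (1.1 equiv), MeOH–CH2Cl2 (1:4), −20 °C to rt; then PPTS (10 mol %), rt
Reagents that add atoms: methanol (CO)
Why: Proposed new method: ligand exchange of the C5 phenol on PhI(OAc)2 and loss of iodobenzene give a phenoxenium-type species that methanol captures at the methoxy-bearing C6, so ring A becomes the 6,6-dimethoxycyclohexa-2,4-dienone 11, in which C8a is the β-carbon of both the C5 dienone carbonyl and the C4 aryl ketone. The C2 hydroxyl then adds to C8a in a 6-endo-trig oxa-Michael closure of ring C (12), and acid-assisted ionisation of either C6 methoxy group (so the C6 methoxy group of 13 may stem from the solvent) followed by loss of the C8a proton from the Wheland-type cation restores the arene, the net change being a two-electron C–H to C–O oxidation at C8a. The closest known reaction types are the PhI(OAc)2–methanol synthesis of masked ortho-benzoquinones from 2-methoxyphenols, the addition–rearomatisation of nucleophiles on such monoketals and the conjugate addition of alcohols to 2-acylquinones, whereas the intramolecular alcohol version on an acyl-substituted monoketal has not been shown. No stereocentre is created in the product, since C8a of 12 becomes planar on aromatisation, and the C2–O bond is never broken, so the (S) configuration from step 4 is carried through unchanged. The step needs site selectivity for C8a and chemoselectivity for ring A: C8a is the only unsubstituted carbon of ring A, it is doubly activated and it is the only one the tether reaches through a six-membered transition state, C7 is deactivated by its methoxy group, methanol is held at co-solvent level so that it does not compete as the Michael donor, and the silyl ether keeps ring B out of the oxidation. If methanol is captured at the prenyl-bearing C8 instead, the resulting 2,5-dienone still has C8a β to both carbonyls and aromatises by loss of the C8 methoxy group, so both capture modes should converge on 13.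

**Step 6**
Reactants: 13 (2S)-2-[4-(tert-butyldimethylsilyloxy)phenyl]-5-hydroxy-6,7-dimethoxy-8-(3-methylbut-2-enyl)chroman-4-one
Product: 14 (2S)-5-hydroxy-2-(4-hydroxyphenyl)-6,7-dimethoxy-8-(3-methylbut-2-enyl)chroman-4-one
Conditions: TBAF (1.2 equiv), AcOH (1.5 equiv), THF, 0 °C
Reagents that add atoms: none
Why: fluoride-induced cleavage of the aryl silyl ether, buffered with acetic acid so that no phenoxide persists to open the flavanone by retro-oxa-Michael reaction and erode C2, and with no acid strong enough to touch the prenyl group.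

**Compound list**

1 | 1-(2-hydroxy-3,4-dimethoxyphenyl)ethanone (2'-hydroxy-3',4'-dimethoxyacetophenone) | CC(=O)c1ccc(OC)c(OC)c1O | starting material
2 | 1-bromo-3-methylbut-2-ene (prenyl bromide) | CC(C)=CCBr | starting material
3 | 1-[3,4-dimethoxy-2-(3-methylbut-2-enyloxy)phenyl]ethanone | CC(=O)c1ccc(OC)c(OC)c1OCC=C(C)C | intermediate
4 | 2-acetyl-5,6-dimethoxy-6-(2-methylbut-3-en-2-yl)cyclohexa-2,4-dien-1-one (ortho-dienone, racemic, not isolated) | CC(=O)C1=CC=C(OC)C(OC)(C(C)(C)C=C)C1=O | intermediate
5 | 2-acetyl-5,6-dimethoxy-4-(3-methylbut-2-enyl)cyclohexa-2,5-dien-1-one (para-dienone, racemic, not isolated) | CC(=O)C1=CC(CC=C(C)C)C(OC)=C(OC)C1=O | intermediate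
6 | 1-[2-hydroxy-3,4-dimethoxy-5-(3-methylbut-2-enyl)phenyl]ethanone | CC(=O)c1cc(CC=C(C)C)c(OC)c(OC)c1O | intermediate
7 | trimethyl{1-[3,4-dimethoxy-5-(3-methylbut-2-enyl)-2-(trimethylsilyloxy)phenyl]ethenyloxy}silane | C=C(O[Si](C)(C)C)c1cc(CC=C(C)C)c(OC)c(OC)c1O[Si](C)(C)C | intermediate
8 | 4-(tert-butyldimethylsilyloxy)benzaldehyde | O=Cc1ccc(O[Si](C)(C)C(C)(C)C)cc1 | starting material
9 | (S)-3-[4-(tert-butyldimethylsilyloxy)phenyl]-1-[3,4-dimethoxy-5-(3-methylbut-2-enyl)-2-(trimethylsilyloxy)phenyl]-3-(trichlorosilyloxy)propan-1-one (not isolated) | COc1c(O[Si](C)(C)C)c(C(=O)C[C@H](O[Si](Cl)(Cl)Cl)c2ccc(O[Si](C)(C)C(C)(C)C)cc2)cc(CC=C(C)C)c1OC | intermediate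
10 | (S)-3-[4-(tert-butyldimethylsilyloxy)phenyl]-3-hydroxy-1-[2-hydroxy-3,4-dimethoxy-5-(3-methylbut-2-enyl)phenyl]propan-1-one | COc1c(O)c(C(=O)C[C@H](O)c2ccc(O[Si](C)(C)C(C)(C)C)cc2)cc(CC=C(C)C)c1OC | intermediate
11 | 2-{(S)-3-[4-(tert-butyldimethylsilyloxy)phenyl]-3-hydroxypropanoyl}-5,6,6-trimethoxy-4-(3-methylbut-2-enyl)cyclohexa-2,4-dien-1-one (not isolated) | COC1=C(CC=C(C)C)C=C(C(=O)C[C@H](O)c2ccc(O[Si](C)(C)C(C)(C)C)cc2)C(=O)C1(OC)OC | intermediate
12 | (2S)-2-[4-(tert-butyldimethylsilyloxy)phenyl]-5-hydroxy-6,6,7-trimethoxy-8-(3-methylbut-2-enyl)-2,3,6,8a-tetrahydrochromen-4-one (enol form, either C8a epimer, not isolated) | COC1=C(CC=C(C)C)C2O[C@H](c3ccc(O[Si](C)(C)C(C)(C)C)cc3)CC(=O)C2=C(O)C1(OC)OC | intermediate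
13 | (2S)-2-[4-(tert-butyldimethylsilyloxy)phenyl]-5-hydroxy-6,7-dimethoxy-8-(3-methylbut-2-enyl)chroman-4-one | COc1c(O)c2c(c(CC=C(C)C)c1OC)O[C@H](c1ccc(O[Si](C)(C)C(C)(C)C)cc1)CC2=O | intermediate
14 | (2S)-5-hydroxy-2-(4-hydroxyphenyl)-6,7-dimethoxy-8-(3-methylbut-2-enyl)chroman-4-one | COc1c(O)c2c(c(CC=C(C)C)c1OC)O[C@H](c1ccc(O)cc1)CC2=O | target

**Step count**

Total step count: 6. Longest linear sequence: 6 steps (1 to 14); aldehyde 8 is bought and enters at step 4.

**Steps most likely to fail**

Step 5 (proposed new method). Several processes could divert it: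
- methanol or acetate could add to C8a faster than the tethered hydroxyl;
- the dienone could dimerise by Diels–Alder reaction before ring closure;
- the oxidation could run to a para-quinone methide by loss of a benzylic proton of the prenyl group;
- the Michael adduct could revert instead of losing methanol.

The fallback uses known chemistry and places O1 on ring A from the start, closing the O1–C2 bond instead. It sets out from aldehyde 8. Commercial 6'-hydroxy-2',3',4'-trimethoxyacetophenone F1 is brominated at its only free ring position (NBS, MeCN, 0 °C) to give 1-(3-bromo-2-hydroxy-4,5,6-trimethoxyphenyl)ethanone F2. Stille coupling with tributyl(3-methylbut-2-enyl)stannane (Pd(PPh3)4, DMF, 100 °C) gives 1-[2-hydroxy-4,5,6-trimethoxy-3-(3-methylbut-2-enyl)phenyl]ethanone F3. Silylation as in step 3 gives the bis-silyl enol ether F4, and the aldol of step 4 with 8, run with the (R,R)-catalyst, gives the (R)-aldol F5. An intramolecular Mitsunobu etherification (PPh3, DIAD, THF, 0 °C) closes ring C with inversion at C2 to give (2S)-2-[4-(tert-butyldimethylsilyloxy)phenyl]-5,6,7-trimethoxy-8-(3-methylbut-2-enyl)chroman-4-one F6. BCl3 in CH2Cl2 at −78 °C then cleaves only the C5 methyl ether, which is chelated to the C4 ketone, and the route is rejoined at 13.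

Step 4. The ortho-disubstituted enol silane may give low enantioselectivity or the opposite sense of induction, and the aldol may suffer retro-aldol cleavage or dehydration at work-up. The fallback sets out from 6 and 8 and gives up asymmetric catalysis. The lithium dianion of 6 (LiHMDS, 2.2 equiv, THF, −78 °C, acetic acid quench in the cold) adds to 8 to give the racemic aldol F7. Preparative supercritical-fluid chromatography on an amylose tris(3,5-dimethylphenylcarbamate) phase resolves it; the (S)-enantiomer is 10, where the route is rejoined, and the (R)-enantiomer F8 is set aside.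

Step 2. The prenyl group may be lost as isoprene by retro-ene cleavage in competition with the two sigmatropic shifts, or the ortho-dienone may be intercepted before the Cope shift. The fallback sets out from 1 and replaces the rearrangement by a cross-coupling. NBS in MeCN at 0 °C brominates C5', which is para to the hydroxyl and ortho to the C4' methoxy group, to give 1-(5-bromo-2-hydroxy-3,4-dimethoxyphenyl)ethanone F9. Stille coupling with tributyl(3-methylbut-2-enyl)stannane (Pd(PPh3)4, DMF, 100 °C) then gives 6, where the route is rejoined.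

**Further compounds**

F1 | step 5 | 1-(6-hydroxy-2,3,4-trimethoxyphenyl)ethanone (purchased) | CC(=O)c1c(O)cc(OC)c(OC)c1OC
F2 | step 5 | 1-(3-bromo-2-hydroxy-4,5,6-trimethoxyphenyl)ethanone | CC(=O)c1c(O)c(Br)c(OC)c(OC)c1OC
F3 | step 5 | 1-[2-hydroxy-4,5,6-trimethoxy-3-(3-methylbut-2-enyl)phenyl]ethanone | CC(=O)c1c(O)c(CC=C(C)C)c(OC)c(OC)c1OC
F4 | step 5 | trimethyl{1-[4,5,6-trimethoxy-3-(3-methylbut-2-enyl)-2-(trimethylsilyloxy)phenyl]ethenyloxy}silane | C=C(O[Si](C)(C)C)c1c(O[Si](C)(C)C)c(CC=C(C)C)c(OC)c(OC)c1OC
F5 | step 5 | (R)-3-[4-(tert-butyldimethylsilyloxy)phenyl]-3-hydroxy-1-[2-hydroxy-4,5,6-trimethoxy-3-(3-methylbut-2-enyl)phenyl]propan-1-one | COc1c(OC)c(OC)c(C(=O)C[C@@H](O)c2ccc(O[Si](C)(C)C(C)(C)C)cc2)c(O)c1CC=C(C)C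
F6 | step 5 | (2S)-2-[4-(tert-butyldimethylsilyloxy)phenyl]-5,6,7-trimethoxy-8-(3-methylbut-2-enyl)chroman-4-one | COc1c(OC)c2c(c(CC=C(C)C)c1OC)O[C@H](c1ccc(O[Si](C)(C)C(C)(C)C)cc1)CC2=O
F7 | step 4 | racemic 3-[4-(tert-butyldimethylsilyloxy)phenyl]-3-hydroxy-1-[2-hydroxy-3,4-dimethoxy-5-(3-methylbut-2-enyl)phenyl]propan-1-one | COc1c(O)c(C(=O)CC(O)c2ccc(O[Si](C)(C)C(C)(C)C)cc2)cc(CC=C(C)C)c1OC
F8 | step 4 | (R)-3-[4-(tert-butyldimethylsilyloxy)phenyl]-3-hydroxy-1-[2-hydroxy-3,4-dimethoxy-5-(3-methylbut-2-enyl)phenyl]propan-1-one | COc1c(O)c(C(=O)C[C@@H](O)c2ccc(O[Si](C)(C)C(C)(C)C)cc2)cc(CC=C(C)C)c1OC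
F9 | step 2 | 1-(5-bromo-2-hydroxy-3,4-dimethoxyphenyl)ethanone | CC(=O)c1cc(Br)c(OC)c(OC)c1O
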